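The constants used here were chosen freely, and the outcome is calculated.

Amounts first: each flask receives 0.900 equiv of partner on 0.020 M of starting material, and the flasks differ in which of the two is fed.

| setting | dawn | noon | autumn |
|---|---|---|---|
| starting material | 0.020 M | 0.020 M | 0.020 M (fed, over 40 min) |
| partner | 0.900 equiv (fed, over 40 min) | 0.900 equiv | 0.900 equiv |
| time | 1.0 h | 1.0 h | 1.0 h |
| remark | all else is in the flask from the start; the feed brings no volume worth counting | everything together at the start | all else is in the flask from the start; the feed brings no volume worth counting |

    single product + by-product → side product (k1 = 1.36 /M/min)
    starting material + partner → single product + by-product (k2 = 2.01 /M/min)
    partner + other mono adduct → double product + by-product (k3 = 0.879 /M/min)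
    partner + single product → double product + by-product (k4 = 2.21 /M/min)
    starting material + partner → other mono adduct + by-product (k5 = 0.0723 /M/min)
    partner → decomposed reagent (k6 = 0.114 /min)

- the flask with the highest amount of single product, in percent of the starting material charged ("all alike" if they lie within 1.5 percentage points) (dawn / noon / autumn / all alike)
- final single product, as a percentage of the starting material charged, in dawn
- final single product, as a percentage of the starting material charged, in noon
- final single product, as a percentage of the starting material charged, in autumn

At the start, before any product stands, partner has two exits, coupling with starting material and decomposition; later it also reacts with single product and other mono adduct. Dividing one rate by the other cancels [partner] and time. With [starting material] as charged, the couplings consume partner at 0.0416 /min against 0.114 /min, so the capture share, coupling rate over coupling plus decomposition rate, is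

capture share = 26.8%

The ladder in noon, from the fastest rung, is a set of half-lives. Partner decomposes in 0.10 h, shorter than the 0.29 h of single product against partner and the 0.32 h of starting material. Other mono adduct follows at 0.73 h. Slower still, by-product at its reckoned level of

0.00482 M

gives single product a half-life of 1.76 h, longer than the run. Single product therefore peaks and then erodes slowly, and in dawn it forms later and meets less of that erosion.

In autumn, [starting material] climbs during the feed. At partner's lifetime of 8.77 min it has reached 0.00439 M, so

capture share, autumn = 7.42%

This is lower than the share for noon. My reckoning stops at rough estimates for single product, before any further loss: 23.2% for dawn and noon, 6.44% for autumn.

The forecast names dawn, with 15%, 13.8% and 5% for dawn, noon and autumn, all below those estimates. Its ground: “only about a quarter of the partner reaches starting material in dawn and noon”.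

The simulation gives dawn as the highest, with 15.4%, 13.6% and 4.58%, so the forecast stands. Dawn ends with 79% of its starting material unreacted and 0.74% of its partner, the limiting reagent here.

Noon's decomposed reagent, 0.0132 M, leaves 26.7% of its partner charge undecomposed, a part that includes what single product and other mono adduct took up, beside the share of 26.8% reckoned for the start. Autumn's, 0.0168 M, leaves 6.58% on the same count, beside 7.42%. The neighbour is autumn charged with 3.60 equiv of partner. Taken over unchanged, autumn's share of 7.42% gives single product a rough 25.8%, though this neighbour's larger partner charge also takes up fed starting material during the climb, which that share ignores. That neighbour ends with 0.0675 M of decomposed reagent, so 6.25% of its partner charge undecomposed, 82.0% of starting material left, 4.56% of double product and 10.3% of single product.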